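## Analysis of the target

Germacrane locants are used throughout: C1–C10 for the ring, C11–C13 for the lactone carbons, C14 on C10 and C15 on C4.

- The target is a germacranolide: a ten-membered carbocycle fused at C6–C7 to a butenolide (O–C12(=O)–C11=C7).
- It carries an acetoxymethyl group (C13) on C11, an (R)-2-methylbutanoate on the allylic C8, a free hydroxymethyl group (C14) on C10 and a methyl group on C4.
- Around the ring a 1,10-epoxide, a Z C2=C3 alkene and a 4,5-epoxide follow one another, so both epoxides are vinyl epoxides.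
- The six ring stereocentres are 1R, 4R, 5S, 6S, 8S and 10S. The 1,10-epoxide is trans (C2 and C9 on opposite faces, as from a ring-trans C1=C10 alkene) and the 4,5-epoxide is cis (C3 and C6 on the same face).
- Sensitive features are the two vinyl epoxides (acid, zerovalent palladium, SN2′ attack), the 2,3-epoxy alcohol at C14/C10/C1, the allylic acetate, and the butenolide γ-hydrogen at C6, which is flanked by potential leaving groups at C13 and C8.
- The difficulty lies in closing a medium ring with defined alkene geometry and then placing six oxygen functions around it in an order that none of these groups forbids.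
- The strategy rests on the six-atom array C6(O)–C7–C8(O)–C9–C10–C1. If C1 and C6 are joined, the array becomes a 3-oxy-1,5-diene on a six-membered ring C1–C6 that already holds C2=C3 and the C4/C5 oxygens. A [3,3] shift of that ring returns the ten-membered ring with the C6 carbonyl, the C1=C10 alkene and the C8 stereocentre.

## Retrosynthetic reasoning

**1,10-Epoxide (42 ⇒ 41).** The two C–O bonds of the 1,10-epoxide are cut last. This epoxide is the most fragile group and, with the free C14 hydroxyl, forms an epoxy alcohol that would not survive base. Dienol 41 has only one hydroxyl, so a hydroxyl-directed, reagent-controlled epoxidation can pick C1=C10 and its face; the ring-trans alkene in 41 is carried over as the trans epoxide.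

**C14 silyl ether and 4,5-epoxide (41 ⇒ 40 ⇒ 39).** The C14 oxygen is masked as a silyl ether in 40. The 4,5-epoxide is opened at C5–O to the trans-diol 39. The forward closure lets the tertiary C4 oxygen displace an activated C5 oxygen with inversion, so the cis epoxide comes from diol stereochemistry set early on a six-membered ring, not from a face-selective epoxidation of a conjugated triene.

**Acyl groups (39 ⇒ 38 ⇒ 36 ⇒ 35 ⇒ 34).** The ester C–O bond at C8 and the acetate C–O bond at C13 are cut, leading through alcohol 36 (after unmasking the C8 ether) to the hydroxymethyl butenolide 34. Acylation at oxygen touches none of the stereocentres, and the order keeps C8 as an ether while palladium is in use.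

**C11–C13 bond (34 ⇒ 32 ⇒ 31 ⇒ 29).** C13 is attached by cross-coupling of 33 with the alkenyl triflate 32, which comes from the 3-hydroxybutenolide 31 and hence from the hydroxy lactone 29. This places the C7=C11 double bond without any stereospecific elimination, because 31 can enolise in one direction only. The coupling must precede both epoxides, since zerovalent palladium would ionise a vinyl epoxide.

**Lactone and C7–C11 bond (29 ⇒ 27 ⇒ 24 + 25).** The lactone O–C12 bond, the C6–H bond and the C7–C11 bond are cut, giving ketone 24 and the two-carbon aldehyde 25. The forward steps are an aldol at C7, reduction of C6 and lactonisation. The forward reduction has to set C6 (S); C7 and C11 need no control because both become sp2.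

**Key disconnection (24 ⇒ 21).** C8–C9 is cut and C1–C6 is joined, which contracts the ten-membered ring to cyclohexenol 21.

- The ring is formed by a unimolecular ring expansion, with no macrocyclisation.
- The C6 oxygen arrives as a ketone whose enolisable C7 methylene is free for the aldol.
- The C8 oxygen arrives with its configuration through the enol ether.
- The two alkenyl groups in 21 must be trans. A cis pair would force one ring bond axial in the chair and lead to a ring-cis C1=C10, from which only a cis-1,10-epoxide could follow. The trans pair has a single chair and gives the ring-trans alkene that the target's epoxide requires.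

**C6–C7 bond (21 ⇒ 18 + 8; 8 ⇒ 6 ⇒ 3 + 4).** The C6–C7 bond is cut to ketone 18 and the (E)-alkoxyvinyl iodide 8. Addition to the carbonyl from the face opposite the C1 and C5 substituents gives the trans relationship of the alkenyl groups. Iodide 8 goes back to ynol ether 6, and 6 to 3 and 4, which supply the C8 oxygen and the carbons C7 and C8.

**C1–C10 bond (18 ⇒ 17 ⇒ 15 + 2; 2 ⇒ 1).** Ketone 18 is labile (its C1–H is α to the carbonyl and doubly allylic), so it is made only by a neutral oxidation of alcohol 17. The C1–C10 bond of 17 is cut to the vinyl epoxide 15 and the alkenyl bromide 2, made from 1. Anti opening at the allylic carbon sets C1 and leaves C2=C3 in place without any dienolate chemistry, which would risk aromatisation by loss of the C4 oxygen.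

**Six-membered ring (15 ⇒ 14 ⇒ 13 ⇒ 12 ⇒ 11 ⇒ 10 ⇒ 9).** Epoxide 15 comes from diene 14, the diene from the dibromide 13 of cyclohexene 12, and 12 from trans-diol 11, epoxide 10 and the achiral diene 9. One asymmetric epoxidation of 9 fixes the absolute configuration; every later stereocentre is derived from C4 and C5 by substrate control.

## Alternatives that were turned down

**Alternative 1: ring closure by sulfonium ylide epoxidation at C1–C10.**
- Disconnection: the C1–C10 bond together with the C1–O bond of the 1,10-epoxide. This leads from the diepoxy lactone A1 to the open-chain salt A2, with a C10 ketone at one end and a diphenylsulfonium group on the allylic C1 at the other.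
- Forward key step: a hindered amide base removes a C1 proton of A2, the ylide adds to the C10 carbonyl, and the betaine collapses with loss of the sulfide. Ring and epoxide of A1 form together.
- For it: it is convergent, the most labile epoxide arrives at the very end, and butenolide and 4,5-epoxide can be built on an open chain.
- Against it for this target:
  - A ten-membered ring closed by carbonyl addition must beat oligomerisation and transannular strain.
  - The allylic ylide is ambident and can rearrange by a [2,3] shift.
  - Nothing in A2 dictates the trans relationship of C2 and C9 or the face at C10.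
  - The strong base meets the acidic C6–H of the butenolide, with leaving groups at C13 and C8 next to it, and an enolisable ketone.
- Comparison: on convergence, and on sparing a late epoxidation of a medium-ring alkene, Alternative 1 is the stronger plan. The chosen strategy offers in its place a ring formation without entropic penalty, and a chair that fixes the C1=C10 geometry and C8 at once.

**Alternative 2: photochemical opening of a cis-fused bicyclic diene.**
- Disconnection: the C5–C10 bond is restored, leading from trienolide A3 to the cis-fused 1,3-diene lactone A4 of the eudesmane type.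
- Forward key step: irradiation of A4 opens the cyclohexadiene ring in a conrotatory six-electron process, breaks C5–C10 and merges the two rings into the ten-membered triene A3.
- For it: a decalin such as A4 is rigid and its stereocentres are easy to set. One step creates the ring and three alkenes, and lactone, ester and acetate are already in place. In step count it is the shortest plan.
- Against it:
  - The reaction ends in a photostationary mixture; the triene can reclose, isomerise or react further, and the butenolide is a chromophore itself.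
  - A3 as formulated has C1=C10 ring-cis and C4=C5 ring-trans. This is the reverse of what the trans-1,10- and cis-4,5-epoxides need, and nothing in A4 favours the other conrotatory sense.
  - Two epoxidations would then have to pick two of three conjugated alkenes, and their faces, with no directing group at C4/C5.
- Comparison: Alternative 2 wins on step economy. The chosen strategy gives geometric certainty at C1=C10, keeps C2=C3 Z by ring constraint, and brings the C4 and C5 oxygens with fixed configuration.

**Alternative 3: [2,3]-Wittig contraction of a 13-membered ether.**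
- Disconnection: the C6–C7 bond, leading from trienol A5 to the 13-membered diallylic ether A6 in which oxygen links C6 and C13.
- Forward key step: an alkyllithium metallates C6 of A6; the [2,3] shift forms C6–C7, breaks O–C13 and gives the ten-membered carbocycle A5 with a C6 hydroxyl and a C11=C13 methylene.
- For it: a 13-membered ether closes more easily than a ten-membered carbocycle. The shift makes the C6–C7 bond and the C6 oxygen in one step and can relay alkene geometry into the C6/C7 relationship, and A5 carries the three-carbon unit for the lactone.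
- Against it:
  - C6 and C13 are both α-oxy allylic and compete for metallation.
  - The C6 carbanion is the terminus of a triene, so the charge is spread over seven carbons and other shifts and alkene isomerisation can leak in.
  - The triene geometry of A5 again does not fit the two epoxides.
  - After the key step C12 must be oxidised, the methylene moved into the ring with oxygen transposed to C13, and two epoxides placed on a triene.
- Comparison: for the direct installation of the C6 oxygen Alternative 3 is the stronger plan, because the chosen route must reduce a C6 ketone later. The chosen strategy offers a rearrangement with one sensible pathway and a regiodefined nucleophilic site at C7.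

Key step: step 13

Remarks on the chemistry:
- The D-fructose-derived Shi ketone is assumed to epoxidise diene 9 with the facial sense usual for trisubstituted cycloalkenes; if the sense were opposite, the enantiomeric ketone would be used with nothing else changed.
- C2′ of the ester is R as drawn, so (R)-2-methylbutanoic acid is used.

## Route

Step 1
Reactants: 1 2-bromoprop-2-en-1-ol
Product: 2 tert-butyl[(2-bromoprop-2-en-1-yl)oxy]diphenylsilane
Conditions: TBDPSCl, imidazole, DMF, 0 °C → rt
Reagents that add atoms: tert-butyl(chloro)diphenylsilane, CC(C)(C)[Si](Cl)(c1ccccc1)c1ccccc1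
Why: Standard silylation of a primary allylic alcohol; the bulky silyl group is chosen to suppress O→C silyl migration in the later alkenyllithium and to outlast removal of the triethylsilyl groups.

Step 2
Reactants: 3 4-methoxybenzyl alcohol; 4 trichloroethylene
Product: 6 1-(ethynyloxymethyl)-4-methoxybenzene, via dichlorovinyl ether 5 (not isolated)
Conditions: KH, THF, 0 °C; 4, −50 °C → rt; n-BuLi, −78 → −40 °C; MeOH
Reagents that add atoms: none
Why: The alkoxide adds to dichloroacetylene formed in situ from trichloroethylene, and n-BuLi then effects elimination and chlorine–lithium exchange to the lithium alkynyl ether, which is protonated (ynol ether synthesis from an alcohol and trichloroethylene). The product is kept cold and used promptly because benzylic alkynyl ethers rearrange on warming.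

Step 3
Reactants: 6 1-(ethynyloxymethyl)-4-methoxybenzene
Product: 8 1-{[(E)-2-iodoethenyl]oxymethyl}-4-methoxybenzene, via alkenylzirconocene chloride 7 (not isolated)
Conditions: Cp2Zr(H)Cl, THF, 0 °C → rt; I2, −78 → 0 °C
Reagents that add atoms: iodine, II
Why: Hydrozirconation is a syn addition that places zirconium on the terminal carbon, and iodinolysis retains configuration, so the E geometry of the 2-alkoxyvinyl iodide is fixed by mechanism (hydrozirconation–iodination).

Step 4
Reactants: 9 1-methylcyclohexa-1,4-diene
Product: 10 (1S,6R)-1-methyl-7-oxabicyclo[4.1.0]hept-3-ene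
Conditions: D-fructose-derived Shi ketone (cat.), KHSO5 (Oxone), K2CO3, Bu4NHSO4 (cat.), MeCN/CH2(OMe)2/aq. buffer, 0 °C
Reagents that add atoms: potassium peroxymonosulfate (KHSO5), [K+].[O-]S(=O)(=O)OO
Why: Shi epoxidation; the chiral dioxirane attacks the electron-rich trisubstituted alkene in preference to the cis-disubstituted one, and its spiro transition state should deliver oxygen to the face that gives the (1S,6R) epoxide. This step sets the absolute configuration of the whole route.

Step 5
Reactants: 10 (1S,6R)-1-methyl-7-oxabicyclo[4.1.0]hept-3-ene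
Product: 11 (1R,2R)-1-methylcyclohex-4-ene-1,2-diol
Conditions: HClO4 (cat.), THF/H2O, 0 °C → rt
Reagents that add atoms: water, O
Why: Acid-catalysed epoxide hydrolysis; water attacks the tertiary carbon (C4) from the rear, so C4 is inverted while C5 keeps its oxygen, which gives the trans-diol.

Step 6
Reactants: 11 (1R,2R)-1-methylcyclohex-4-ene-1,2-diol
Product: 12 (1R,2R)-1-methyl-1,2-bis(triethylsilyloxy)cyclohex-4-ene
Conditions: TESOTf, 2,6-lutidine, CH2Cl2, −78 → 0 °C
Reagents that add atoms: triethylsilyl trifluoromethanesulfonate, CC[Si](CC)(CC)OS(=O)(=O)C(F)(F)F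
Why: The silyl triflate silylates the tertiary as well as the secondary hydroxyl; triethylsilyl is chosen because both ethers can later be removed with buffered HF without loss of the tert-butyldiphenylsilyl ether.

Step 7
Reactants: 12 (1R,2R)-1-methyl-1,2-bis(triethylsilyloxy)cyclohex-4-ene
Product: 13 (1R,2R)-4,5-dibromo-1-methyl-1,2-bis(triethylsilyloxy)cyclohexane (trans-dibromide)
Conditions: Br2, CH2Cl2, −78 °C
Reagents that add atoms: bromine, BrBr
Why: Electrophilic anti addition of bromine to the only alkene; either trans-dibromide serves, because both new stereocentres are erased in step 8.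

Step 8
Reactants: 13 (1R,2R)-4,5-dibromo-1-methyl-1,2-bis(triethylsilyloxy)cyclohexane
Product: 14 (5R,6R)-5-methyl-5,6-bis(triethylsilyloxy)cyclohexa-1,3-diene
Conditions: DBU, toluene, 90 °C
Reagents that add atoms: none
Why: Double E2 dehydrobromination; hydrogens anti to bromine are available only at C6 and C3, so the conjugated diene C6=C1–C2=C3 is the diene that forms, and a silyloxide is too poor a leaving group for aromatisation under these conditions.

Step 9
Reactants: 14 (5R,6R)-5-methyl-5,6-bis(triethylsilyloxy)cyclohexa-1,3-diene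
Product: 15 (1S,4R,5R,6S)-4-methyl-4,5-bis(triethylsilyloxy)-7-oxabicyclo[4.1.0]hept-2-ene
Conditions: mCPBA, NaHCO3, CH2Cl2, 0 °C
Reagents that add atoms: 3-chloroperoxybenzoic acid, OOC(=O)c1cccc(Cl)c1
Why: Peracid epoxidation of a conjugated diene stops at the monoepoxide; the C6=C1 alkene reacts because C2=C3 is shielded on both faces by the fully substituted C4, and the peracid approaches anti to the C5 silyloxy group.

Step 10
Reactants: 15 (1S,4R,5R,6S)-4-methyl-4,5-bis(triethylsilyloxy)-7-oxabicyclo[4.1.0]hept-2-ene; 2 tert-butyl[(2-bromoprop-2-en-1-yl)oxy]diphenylsilane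
Product: 17 (1S,2S,5R,6R)-2-[3-(tert-butyldiphenylsilyloxy)prop-1-en-2-yl]-5-methyl-5,6-bis(triethylsilyloxy)cyclohex-3-en-1-ol, via alkenyllithium 16 (not isolated)
Conditions: 2, t-BuLi (2 equiv), Et2O, −78 °C; BF3·OEt2; then 15, −78 °C; aq. NaHCO3
Reagents that add atoms: none
Why: Lewis-acid-assisted SN2 opening of a vinyl epoxide by an alkenyllithium (organolithium/BF3 epoxide opening); attack occurs at the allylic carbon C1 with inversion, the SN2′ terminus C3 being blocked by the quaternary C4. This sets C1 trans to the C6 oxygen and cis to the C5 silyloxy group.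

Step 11
Reactants: 17 (1S,2S,5R,6R)-2-[3-(tert-butyldiphenylsilyloxy)prop-1-en-2-yl]-5-methyl-5,6-bis(triethylsilyloxy)cyclohex-3-en-1-ol
Product: 18 (2S,3R,6S)-6-[3-(tert-butyldiphenylsilyloxy)prop-1-en-2-yl]-3-methyl-2,3-bis(triethylsilyloxy)cyclohex-4-en-1-one
Conditions: Dess–Martin periodinane, NaHCO3, CH2Cl2, 0 °C
Reagents that add atoms: none
Why: Dess–Martin oxidation under buffered, non-basic conditions keeps the doubly activated C1–H from epimerising and the C2=C3 alkene from moving into conjugation; the 2,6-cis arrangement of the C1 and C5 substituents is also the thermodynamically preferred one. The ketone is used at once.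

Step 12
Reactants: 18 (2S,3R,6S)-6-[3-(tert-butyldiphenylsilyloxy)prop-1-en-2-yl]-3-methyl-2,3-bis(triethylsilyloxy)cyclohex-4-en-1-one; 8 1-{[(E)-2-iodoethenyl]oxymethyl}-4-methoxybenzene
Product: 21 (1S,2R,3R,6S)-6-[3-(tert-butyldiphenylsilyloxy)prop-1-en-2-yl]-1-[(E)-2-(4-methoxybenzyloxy)ethenyl]-3-methyl-2,3-bis(triethylsilyloxy)cyclohex-4-en-1-ol, via vinyllithium 19 (not isolated), via vinylcerium dichloride 20 (not isolated)
Conditions: 8, t-BuLi (2 equiv), Et2O, −78 °C; CeCl3, THF, −78 °C; then 18, −78 °C; aq. NaHCO3
Reagents that add atoms: none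
Why: Organocerium 1,2-addition; the weakly basic cerium reagent adds to the easily enolised ketone instead of deprotonating C1. It enters equatorially from the face opposite the pseudoaxial C4 methyl and the C1 and C5 substituents, which places the alkoxyvinyl group trans to the C1 alkenyl group and sets C6 (S).

Step 13
Reactants: 21 (1S,2R,3R,6S)-6-[3-(tert-butyldiphenylsilyloxy)prop-1-en-2-yl]-1-[(E)-2-(4-methoxybenzyloxy)ethenyl]-3-methyl-2,3-bis(triethylsilyloxy)cyclohex-4-en-1-ol
Product: 24 (4R,5S,8S)-10-[(tert-butyldiphenylsilyloxy)methyl]-8-(4-methoxybenzyloxy)-4-methyl-4,5-bis(triethylsilyloxy)cyclodeca-1(10),2-dien-6-one with ring-trans C1=C10 and Z C2=C3 (germacrane locants), via potassium alkoxide 22 (not isolated), via potassium enolate 23 (not isolated)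
Conditions: KH, 18-crown-6, THF, 0 °C; then AcOH, THF, −78 °C
Reagents that add atoms: none
Why: KH with 18-crown-6 converts the tertiary alcohol into a loosely ion-paired alkoxide whose oxygen weakens the adjacent, doubly allylic C1–C6 bond; a concerted [3,3] shift (anionic oxy-Cope rearrangement) then forms C8–C9 and breaks C1–C6, and the enolate is protonated to the ketone by the cold acidic quench. The closest known reaction type is the anionic oxy-Cope ring expansion of trans-1,2-dialkenylcyclohexanols to cyclodec-5-enones with a trans ring alkene. The ten-membered ring is not closed by a cyclisation in the usual sense: it arises by four-atom expansion of the six-membered ring, the new C8–C9 bond forming inside the six-centre chair while the old ring bond opens. Because the two alkenyl groups are trans and both equatorial, only one chair is available, with the ring bonds C1–C2 and C6–C5 equatorial on the pericyclic chair; this makes C1=C10 ring-trans (C2 and C9 trans), the geometry the trans-1,10-epoxide needs. The new stereocentre C8 is set by chirality transfer from C1 and C6 through this chair, the E enol ether placing the C8 oxygen equatorial, which gives C8 S. The step needs chair over boat selectivity, reaction through the exocyclic alkenyl group and not through the ring C2=C3 (which would require a strained boat across the ring), and survival of the β-alkoxy enolate. The labile C1–C6 bond should let the shift run near 0 °C, where loss of the C8 alkoxide from the enolate and silyl migration from O5 to O6 are slow; C4 and C5 are spectators and keep their configuration.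

Step 14
Reactants: 24 the ten-membered dienone of step 13; 25 ethyl glyoxylate
Product: 27 ethyl 2-hydroxy-2-[(4R,5S,8S)-6-oxo-cyclodecadienyl-7-yl]acetate (aldol adduct of 24 at C7; mixture of epimers at C7 and C11), via lithium enolate 26 (not isolated)
Conditions: LiN(iPr)2, THF, −78 °C; 25 (freshly distilled), −78 °C; AcOH
Reagents that add atoms: none
Why: Kinetic deprotonation occurs at the unhindered C7 methylene and not at the C5 methine flanked by the quaternary C4, and the lithium enolate adds to the non-enolisable aldehyde at −78 °C before β-elimination of the C8 alkoxide can compete (directed aldol addition). The configurations at C7 and C11 are left uncontrolled because both centres become sp2 in step 16.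

Step 15
Reactants: 27 the aldol adduct of step 14
Product: 29 (4R,5R,6S,8S)-11-hydroxy-6,12-olide (α-hydroxy-γ-lactone fused at C6–C7; epimers at C7 and C11), via hydroxy ester 28 (not isolated)
Conditions: LiBH(s-Bu)3, THF, −78 °C; AcOH; then PPTS (cat.), PhH, 40 °C
Reagents that add atoms: none
Why: Hydride reduction under Felkin–Anh control by the α-silyloxy group at C5 (hydride anti to the C5–O bond) should give the 5,6-syn alcohol, that is C6 S. The γ-hydroxy ester then lactonises under mild acid catalysis (5-exo-trig) with loss of ethanol.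

Step 16
Reactants: 29 the hydroxy lactone of step 15
Product: 31 (4R,5R,6S,8S)-11-hydroxy-7(11)-en-6,12-olide (3-hydroxybutenolide), via oxo lactone 30 (not isolated)
Conditions: Dess–Martin periodinane, NaHCO3, CH2Cl2, 0 °C → rt
Reagents that add atoms: none
Why: Dess–Martin oxidation of the secondary α-hydroxy lactone; the 2-oxo lactone can enolise only towards C7, so all epimers at C7 and C11 converge on one enol with the C7=C11 double bond in place.

Step 17
Reactants: 31 the 3-hydroxybutenolide of step 16
Product: 32 (4R,5R,6S,8S)-11-(trifluoromethylsulfonyloxy)-7(11)-en-6,12-olide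
Conditions: Tf2O, 2,6-lutidine, CH2Cl2, −78 °C
Reagents that add atoms: trifluoromethanesulfonic anhydride, O=S(=O)(OS(=O)(=O)C(F)(F)F)C(F)(F)F
Why: O-Sulfonylation of the acidic enol with a hindered pyridine base gives the alkenyl triflate without exposing the γ-hydrogen at C6 to a strong base.

Step 18
Reactants: 32 the alkenyl triflate of step 17; 33 (tributylstannyl)methanol
Product: 34 (4R,5R,6S,8S)-13-hydroxy-7(11)-en-6,12-olide (α-hydroxymethyl butenolide)
Conditions: Pd(PPh3)4 (cat.), LiCl, 1,4-dioxane, 70 °C
Reagents that add atoms: none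
Why: Stille coupling of an electron-poor alkenyl triflate with a hydroxymethylstannane; oxidative addition is fast at the α-carbonyl triflate and LiCl assists transmetalation. The step is placed before any vinyl epoxide exists, and silyl ethers, the 4-methoxybenzyl ether and the diene are not ionised by zerovalent palladium.

Step 19
Reactants: 34 the hydroxymethyl butenolide of step 18
Product: 35 (4R,5R,6S,8S)-13-acetoxy-7(11)-en-6,12-olide
Conditions: Ac2O, pyridine, DMAP (cat.), CH2Cl2, 0 °C
Reagents that add atoms: acetic anhydride, CC(=O)OC(C)=O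
Why: Acetylation of the only free hydroxyl under weakly basic conditions.

Step 20
Reactants: 35 the acetate of step 19
Product: 36 (4R,5R,6S,8S)-13-acetoxy-8-hydroxy-7(11)-en-6,12-olide
Conditions: DDQ, CH2Cl2/pH 7 buffer, 0 °C
Reagents that add atoms: none
Why: Oxidative cleavage of the 4-methoxybenzyl ether by hydride abstraction and hydrolysis of the oxocarbenium ion; C8 keeps its oxygen and its configuration.

Step 21
Reactants: 36 the C8 alcohol of step 20; 37 (R)-2-methylbutanoic acid
Product: 38 (4R,5R,6S,8S)-13-acetoxy-8-[(R)-2-methylbutanoyloxy]-7(11)-en-6,12-olide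
Conditions: EDC·HCl, DMAP (cat.), CH2Cl2, 0 °C → rt
Reagents that add atoms: none
Why: Carbodiimide esterification (Steglich); acylation at oxygen leaves C8 untouched, and the low temperature with only catalytic DMAP limits ketene formation from the α-branched acid, so C2′ stays R.

Step 22
Reactants: 38 the ester of step 21
Product: 39 (4R,5R,6S,8S)-13-acetoxy-4,5-dihydroxy-8-[(R)-2-methylbutanoyloxy]-7(11)-en-6,12-olide
Conditions: HF·pyridine, pyridine, THF, 0 °C
Reagents that add atoms: none
Why: Buffered HF cleaves the secondary and tertiary triethylsilyl ethers much faster than the primary tert-butyldiphenylsilyl ether; acetate, ester and butenolide tolerate the weakly acidic medium.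

Step 23
Reactants: 39 the diol of step 22
Product: 40 (4R,5S,6S,8S)-13-acetoxy-4,5-epoxy-8-[(R)-2-methylbutanoyloxy]-7(11)-en-6,12-olide
Conditions: PPh3, DIAD, toluene, 0 °C → rt
Reagents that add atoms: none
Why: Mitsunobu cyclodehydration of a vicinal diol; only the secondary C5 hydroxyl is turned into an oxyphosphonium leaving group, and the tertiary C4 hydroxyl displaces it (3-exo-tet) with inversion at C5. This gives the cis-4,5-epoxide without a free alkoxide that could deprotonate C6 of the butenolide.

Step 24
Reactants: 40 the 4,5-epoxide of step 23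
Product: 41 (4R,5S,6S,8S)-13-acetoxy-4,5-epoxy-14-hydroxy-8-[(R)-2-methylbutanoyloxy]-germacra-1(10),2,7(11)-trien-6,12-olide (dienol)
Conditions: Bu4NF, AcOH, THF, 0 °C → rt
Reagents that add atoms: none
Why: Fluoride desilylation buffered with acetic acid frees the primary C14 hydroxyl while the medium stays non-basic, so the acetate, the butenolide and the vinyl epoxide are preserved.

Step 25
Reactants: 41 the dienol of step 24
Product: 42 the target, (1R,4R,5S,6S,8S,10S)-13-acetoxy-1,10:4,5-diepoxy-14-hydroxy-8-[(R)-2-methylbutanoyloxy]germacra-2,7(11)-dien-6,12-olide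
Conditions: Ti(OiPr)4 (cat.), diethyl L-(+)-tartrate (cat.), t-BuOOH, 4 Å MS, CH2Cl2, −20 °C
Reagents that add atoms: tert-butyl hydroperoxide, CC(C)(C)OO
Why: Sharpless asymmetric epoxidation; the titanium tartrate complex binds the only hydroxyl and epoxidises the adjacent C1=C10 alkene of the dienol, leaving the electron-poor butenolide alkene and the remote C2=C3 alkene alone. Diethyl L-(+)-tartrate should deliver oxygen to the face that gives C1 R and C10 S, and the ring-trans alkene is carried over as the trans epoxide.

## Compound list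

1 | 2-bromoprop-2-en-1-ol | OCC(Br)=C | starting material
2 | tert-butyl[(2-bromoprop-2-en-1-yl)oxy]diphenylsilane | C=C(Br)CO[Si](c1ccccc1)(c1ccccc1)C(C)(C)C | intermediate
3 | 4-methoxybenzyl alcohol | COc1ccc(CO)cc1 | starting material
4 | trichloroethylene | ClC=C(Cl)Cl | starting material
5 | 1-{[(E)-1,2-dichloroethenyl]oxymethyl}-4-methoxybenzene | COc1ccc(CO/C(Cl)=C\Cl)cc1 | intermediate (not isolated)
6 | 1-(ethynyloxymethyl)-4-methoxybenzene | COc1ccc(COC#C)cc1 | intermediate
7 | chloro[(E)-2-(4-methoxybenzyloxy)ethenyl]zirconocene (cyclopentadienyl ligands drawn σ-bonded) | COc1ccc(CO/C=C/[Zr](Cl)(C2C=CC=C2)C2C=CC=C2)cc1 | intermediate (not isolated)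
8 | 1-{[(E)-2-iodoethenyl]oxymethyl}-4-methoxybenzene | COc1ccc(CO/C=C/I)cc1 | intermediate
9 | 1-methylcyclohexa-1,4-diene | CC1=CCC=CC1 | starting material
10 | (1S,6R)-1-methyl-7-oxabicyclo[4.1.0]hept-3-ene | C1=CC[C@]2(C)O[C@@H]2C1 | intermediate
11 | (1R,2R)-1-methylcyclohex-4-ene-1,2-diol | C1=CC[C@@](C)(O)[C@H](O)C1 | intermediate
12 | (1R,2R)-1-methyl-1,2-bis(triethylsilyloxy)cyclohex-4-ene | C1=CC[C@@](C)(O[Si](CC)(CC)CC)[C@H](O[Si](CC)(CC)CC)C1 | intermediate
13 | (1R,2R)-4,5-dibromo-1-methyl-1,2-bis(triethylsilyloxy)cyclohexane, trans-dibromide (one of the two trans diastereomers drawn; both are carried on) | Br[C@@H]1[C@@H](Br)C[C@@](C)(O[Si](CC)(CC)CC)[C@H](O[Si](CC)(CC)CC)C1 | intermediate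
14 | (5R,6R)-5-methyl-5,6-bis(triethylsilyloxy)cyclohexa-1,3-diene | C1=C[C@@](C)(O[Si](CC)(CC)CC)[C@H](O[Si](CC)(CC)CC)C=C1 | intermediate
15 | (1S,4R,5R,6S)-4-methyl-4,5-bis(triethylsilyloxy)-7-oxabicyclo[4.1.0]hept-2-ene | C1=C[C@@H]2O[C@@H]2[C@@H](O[Si](CC)(CC)CC)[C@]1(C)O[Si](CC)(CC)CC | intermediate
16 | [3-(tert-butyldiphenylsilyloxy)prop-1-en-2-yl]lithium | C=C([Li])CO[Si](c1ccccc1)(c1ccccc1)C(C)(C)C | intermediate (not isolated)
17 | (1S,2S,5R,6R)-2-[3-(tert-butyldiphenylsilyloxy)prop-1-en-2-yl]-5-methyl-5,6-bis(triethylsilyloxy)cyclohex-3-en-1-ol | C=C(CO[Si](c1ccccc1)(c1ccccc1)C(C)(C)C)[C@@H]1C=C[C@@](C)(O[Si](CC)(CC)CC)[C@H](O[Si](CC)(CC)CC)[C@H]1O | intermediate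
18 | (2S,3R,6S)-6-[3-(tert-butyldiphenylsilyloxy)prop-1-en-2-yl]-3-methyl-2,3-bis(triethylsilyloxy)cyclohex-4-en-1-one | C=C(CO[Si](c1ccccc1)(c1ccccc1)C(C)(C)C)[C@@H]1C=C[C@@](C)(O[Si](CC)(CC)CC)[C@H](O[Si](CC)(CC)CC)C1=O | intermediate
19 | [(E)-2-(4-methoxybenzyloxy)ethenyl]lithium | COc1ccc(CO/C=C/[Li])cc1 | intermediate (not isolated)
20 | dichloro[(E)-2-(4-methoxybenzyloxy)ethenyl]cerium | COc1ccc(CO/C=C/[Ce](Cl)Cl)cc1 | intermediate (not isolated)
21 | (1S,2R,3R,6S)-6-[3-(tert-butyldiphenylsilyloxy)prop-1-en-2-yl]-1-[(E)-2-(4-methoxybenzyloxy)ethenyl]-3-methyl-2,3-bis(triethylsilyloxy)cyclohex-4-en-1-ol (trans-dialkenyl cyclohexenol, precursor of the key step) | C=C(CO[Si](c1ccccc1)(c1ccccc1)C(C)(C)C)[C@@H]1C=C[C@@](C)(O[Si](CC)(CC)CC)[C@H](O[Si](CC)(CC)CC)[C@@]1(O)/C=C/OCc1ccc(OC)cc1 | intermediate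
22 | potassium alkoxide of 21 | C=C(CO[Si](c1ccccc1)(c1ccccc1)C(C)(C)C)[C@@H]1C=C[C@@](C)(O[Si](CC)(CC)CC)[C@H](O[Si](CC)(CC)CC)[C@@]1([O-])/C=C/OCc1ccc(OC)cc1.[K+] | intermediate (not isolated)
23 | potassium C6–C7 enolate of 24 (C5 and C8 trans on the enolate double bond) | COc1ccc(CO[C@H]2C/C(CO[Si](c3ccccc3)(c3ccccc3)C(C)(C)C)=C/C=C\[C@@](C)(O[Si](CC)(CC)CC)[C@H](O[Si](CC)(CC)CC)/C([O-])=C/2)cc1.[K+] | intermediate (not isolated)
24 | (4R,5S,8S)-10-[(tert-butyldiphenylsilyloxy)methyl]-8-(4-methoxybenzyloxy)-4-methyl-4,5-bis(triethylsilyloxy)cyclodeca-1(10),2-dien-6-one, ring-trans C1=C10 and Z C2=C3 (germacrane locants) | COc1ccc(CO[C@H]2C/C(CO[Si](c3ccccc3)(c3ccccc3)C(C)(C)C)=C/C=C\[C@@](C)(O[Si](CC)(CC)CC)[C@H](O[Si](CC)(CC)CC)C(=O)C2)cc1 | intermediate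
25 | ethyl glyoxylate | CCOC(=O)C=O | starting material
26 | lithium C6–C7 enolate of 24 (enolate geometry not defined) | COc1ccc(CO[C@H]2C/C(CO[Si](c3ccccc3)(c3ccccc3)C(C)(C)C)=C/C=C\[C@@](C)(O[Si](CC)(CC)CC)[C@H](O[Si](CC)(CC)CC)C([O-])=C2)cc1.[Li+] | intermediate (not isolated)
27 | aldol adduct: 24 with a CH(OH)CO2Et group on C7 (4R,5S,8S; epimers at C7 and C11) | COc1ccc(CO[C@H]2C/C(CO[Si](c3ccccc3)(c3ccccc3)C(C)(C)C)=C/C=C\[C@@](C)(O[Si](CC)(CC)CC)[C@H](O[Si](CC)(CC)CC)C(=O)C2C(O)C(=O)OCC)cc1 | intermediate
28 | (4R,5R,6S,8S)-6-hydroxy ester obtained from 27 by reduction (epimers at C7 and C11) | COc1ccc(CO[C@H]2C/C(CO[Si](c3ccccc3)(c3ccccc3)C(C)(C)C)=C/C=C\[C@@](C)(O[Si](CC)(CC)CC)[C@H](O[Si](CC)(CC)CC)[C@@H](O)C2C(O)C(=O)OCC)cc1 | intermediate (not isolated)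
29 | (4R,5R,6S,8S)-11-hydroxy-6,12-olide: γ-lactone fused at C6–C7 with 8-(4-methoxybenzyloxy), 4,5-bis(triethylsilyloxy) and 14-(tert-butyldiphenylsilyloxy) groups (epimers at C7 and C11) | COc1ccc(CO[C@H]2C/C(CO[Si](c3ccccc3)(c3ccccc3)C(C)(C)C)=C/C=C\[C@@](C)(O[Si](CC)(CC)CC)[C@H](O[Si](CC)(CC)CC)[C@H]4OC(=O)C(O)C42)cc1 | intermediate
30 | (4R,5R,6S,8S)-11-oxo-6,12-olide (epimers at C7) | COc1ccc(CO[C@H]2C/C(CO[Si](c3ccccc3)(c3ccccc3)C(C)(C)C)=C/C=C\[C@@](C)(O[Si](CC)(CC)CC)[C@H](O[Si](CC)(CC)CC)[C@H]4OC(=O)C(=O)C42)cc1 | intermediate (not isolated)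
31 | (4R,5R,6S,8S)-11-hydroxy-7(11)-en-6,12-olide (3-hydroxybutenolide) | COc1ccc(CO[C@H]2C/C(CO[Si](c3ccccc3)(c3ccccc3)C(C)(C)C)=C/C=C\[C@@](C)(O[Si](CC)(CC)CC)[C@H](O[Si](CC)(CC)CC)[C@H]4OC(=O)C(O)=C42)cc1 | intermediate
32 | (4R,5R,6S,8S)-11-(trifluoromethylsulfonyloxy)-7(11)-en-6,12-olide | COc1ccc(CO[C@H]2C/C(CO[Si](c3ccccc3)(c3ccccc3)C(C)(C)C)=C/C=C\[C@@](C)(O[Si](CC)(CC)CC)[C@H](O[Si](CC)(CC)CC)[C@H]4OC(=O)C(OS(=O)(=O)C(F)(F)F)=C42)cc1 | intermediate
33 | (tributylstannyl)methanol | OC[Sn](CCCC)(CCCC)CCCC | starting material
34 | (4R,5R,6S,8S)-13-hydroxy-7(11)-en-6,12-olide with 8-(4-methoxybenzyloxy), 4,5-bis(triethylsilyloxy) and 14-(tert-butyldiphenylsilyloxy) groups | COc1ccc(CO[C@H]2C/C(CO[Si](c3ccccc3)(c3ccccc3)C(C)(C)C)=C/C=C\[C@@](C)(O[Si](CC)(CC)CC)[C@H](O[Si](CC)(CC)CC)[C@H]4OC(=O)C(CO)=C42)cc1 | intermediate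
35 | (4R,5R,6S,8S)-13-acetoxy-8-(4-methoxybenzyloxy)-7(11)-en-6,12-olide | COc1ccc(CO[C@H]2C/C(CO[Si](c3ccccc3)(c3ccccc3)C(C)(C)C)=C/C=C\[C@@](C)(O[Si](CC)(CC)CC)[C@H](O[Si](CC)(CC)CC)[C@H]4OC(=O)C(COC(C)=O)=C42)cc1 | intermediate
36 | (4R,5R,6S,8S)-13-acetoxy-8-hydroxy-7(11)-en-6,12-olide | O[C@H]2C/C(CO[Si](c3ccccc3)(c3ccccc3)C(C)(C)C)=C/C=C\[C@@](C)(O[Si](CC)(CC)CC)[C@H](O[Si](CC)(CC)CC)[C@H]4OC(=O)C(COC(C)=O)=C42 | intermediate
37 | (R)-2-methylbutanoic acid | CC[C@@H](C)C(=O)O | starting material
38 | (4R,5R,6S,8S)-13-acetoxy-8-[(R)-2-methylbutanoyloxy]-4,5-bis(triethylsilyloxy)-14-(tert-butyldiphenylsilyloxy)-7(11)-en-6,12-olide | CC[C@@H](C)C(=O)O[C@H]2C/C(CO[Si](c3ccccc3)(c3ccccc3)C(C)(C)C)=C/C=C\[C@@](C)(O[Si](CC)(CC)CC)[C@H](O[Si](CC)(CC)CC)[C@H]4OC(=O)C(COC(C)=O)=C42 | intermediate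
39 | (4R,5R,6S,8S)-13-acetoxy-4,5-dihydroxy-8-[(R)-2-methylbutanoyloxy]-14-(tert-butyldiphenylsilyloxy)-7(11)-en-6,12-olide | CC[C@@H](C)C(=O)O[C@H]2C/C(CO[Si](c3ccccc3)(c3ccccc3)C(C)(C)C)=C/C=C\[C@@](C)(O)[C@H](O)[C@H]4OC(=O)C(COC(C)=O)=C42 | intermediate
40 | (4R,5S,6S,8S)-13-acetoxy-4,5-epoxy-8-[(R)-2-methylbutanoyloxy]-14-(tert-butyldiphenylsilyloxy)-7(11)-en-6,12-olide | CC[C@@H](C)C(=O)O[C@H]2C/C(CO[Si](c3ccccc3)(c3ccccc3)C(C)(C)C)=C/C=C\[C@@]5(C)O[C@H]5[C@H]4OC(=O)C(COC(C)=O)=C42 | intermediate
41 | (4R,5S,6S,8S)-13-acetoxy-4,5-epoxy-14-hydroxy-8-[(R)-2-methylbutanoyloxy]germacra-1(10),2,7(11)-trien-6,12-olide, ring-trans C1=C10 and Z C2=C3 | CC[C@@H](C)C(=O)O[C@H]2C/C(CO)=C/C=C\[C@@]5(C)O[C@H]5[C@H]4OC(=O)C(COC(C)=O)=C42 | intermediate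
42 | (1R,4R,5S,6S,8S,10S)-13-acetoxy-1,10:4,5-diepoxy-14-hydroxy-8-[(R)-2-methylbutanoyloxy]germacra-2,7(11)-dien-6,12-olide | CC[C@@H](C)C(=O)O[C@H]1C[C@@]2(CO)O[C@@H]2/C=C\[C@@]2(C)O[C@H]2[C@H]2OC(=O)C(COC(C)=O)=C12 | target

## Step count and least certain steps

Total step count: 25 steps (steps 1–3 make the two side fragments, steps 4–25 form the main line).
Longest linear sequence: 22 steps, from 9 to 42.

**Step 13 (key step).** Three processes could divert it:
- loss of the C8 alkoxide from the potassium enolate (β-elimination);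
- heterolysis of the doubly allylic C1–C6 bond followed by unselective recombination, which would erase the chair-defined C1=C10 geometry and the C8 configuration;
- migration of the C5 silyl group to the C6 oxygen, which removes the oxyanion that drives the shift.

Fallback: run the rearrangement in neutral form. Starting from 21, the tertiary hydroxyl would be silylated with 1-(trimethylsilyl)imidazole to the trimethylsilyl ether F1. Heating F1 in toluene in a sealed vessel would effect the thermal siloxy-Cope shift through the same chair to the trimethylsilyl enol ether F2. Cold Bu4NF/AcOH would release the ketone and return to the route at 24. No enolate is formed, so neither β-elimination nor silyl migration can occur.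

**Step 15.** Hydride could be delivered from the undesired face of the C6 carbonyl, because the conformation of the ten-membered ring or the C7 substituent may override Felkin control by the C5 silyloxy group.

Fallback: invert C6 after the fact. Starting from 27, the same reduction and lactonisation would then give the C6-epimeric lactone F3. Opening with LiOH in THF/H2O would give the hydroxy acid F4, and Mitsunobu lactonisation (PPh3, DIAD) would close the ring by displacement at C6 with inversion, returning to the route at 29. No acetate or butenolide is present at this stage, so the basic opening is tolerated.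

**Step 23.** Activation of the hindered C5 hydroxyl may be slow, and the oxyphosphonium group could be lost by elimination towards C6 instead of by displacement.

Fallback: separate activation from closure. Starting from 39, the secondary hydroxyl would be mesylated (MsCl, Et3N, CH2Cl2, −20 °C) to the C5 methanesulfonate F5. Brief treatment with Cs2CO3 in MeCN at 0 °C would close the epoxide and return to the route at 40. The risk here is deprotonation at C6, which is why this is the fallback and not the main choice.

**Step 25.** The tartrate may be mismatched with the face of C1=C10 that the ring conformation exposes, leading to slow reaction and to opening of the product vinyl epoxide by the titanium alkoxide.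

Fallback: rely on substrate control before desilylation. Starting from 40, dimethyldioxirane in acetone at −20 °C would epoxidise the most electron-rich alkene, C1=C10, from the outer face of the ring to give the silyl-protected diepoxide F6. Bu4NF/AcOH would then free the C14 hydroxyl and return to the route at 42.

## Further compounds

F1 | step 13 | trimethylsilyl ether of 21 | C=C(CO[Si](c1ccccc1)(c1ccccc1)C(C)(C)C)[C@@H]1C=C[C@@](C)(O[Si](CC)(CC)CC)[C@H](O[Si](CC)(CC)CC)[C@@]1(O[Si](C)(C)C)/C=C/OCc1ccc(OC)cc1
F2 | step 13 | trimethylsilyl enol ether (C6–C7) of 24 | COc1ccc(CO[C@H]2C/C(CO[Si](c3ccccc3)(c3ccccc3)C(C)(C)C)=C/C=C\[C@@](C)(O[Si](CC)(CC)CC)[C@H](O[Si](CC)(CC)CC)/C(O[Si](C)(C)C)=C/2)cc1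
F3 | step 15 | C6 epimer (6R) of lactone 29 | COc1ccc(CO[C@H]2C/C(CO[Si](c3ccccc3)(c3ccccc3)C(C)(C)C)=C/C=C\[C@@](C)(O[Si](CC)(CC)CC)[C@H](O[Si](CC)(CC)CC)[C@@H]4OC(=O)C(O)C42)cc1
F4 | step 15 | (6R)-6,11-dihydroxy acid from opening of F3 | COc1ccc(CO[C@H]2C/C(CO[Si](c3ccccc3)(c3ccccc3)C(C)(C)C)=C/C=C\[C@@](C)(O[Si](CC)(CC)CC)[C@H](O[Si](CC)(CC)CC)[C@H](O)C2C(O)C(=O)O)cc1
F5 | step 23 | C5 methanesulfonate of diol 39 | CC[C@@H](C)C(=O)O[C@H]2C/C(CO[Si](c3ccccc3)(c3ccccc3)C(C)(C)C)=C/C=C\[C@@](C)(O)[C@H](OS(C)(=O)=O)[C@H]4OC(=O)C(COC(C)=O)=C42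
F6 | step 25 | 14-O-tert-butyldiphenylsilyl ether of 42 | CC[C@@H](C)C(=O)O[C@H]1C[C@@]2(CO[Si](c3ccccc3)(c3ccccc3)C(C)(C)C)O[C@@H]2/C=C\[C@@]2(C)O[C@H]2[C@H]2OC(=O)C(COC(C)=O)=C12
A1 | alternative 1 | diepoxy lactone with C8 triethylsilyl ether and C14 tert-butyldimethylsilyl ether | CC[Si](CC)(CC)O[C@H]1C[C@@]2(CO[Si](C)(C)C(C)(C)C)O[C@@H]2/C=C\[C@@]2(C)O[C@H]2[C@H]2OC(=O)C(COC(C)=O)=C12
A2 | alternative 1 | open-chain allylic diphenylsulfonium tetrafluoroborate with C10 ketone | c1ccccc1[S+](c1ccccc1)C/C=C\[C@@]1(C)O[C@H]1[C@H]1OC(=O)C(COC(C)=O)=C1[C@H](CC(=O)CO[Si](C)(C)C(C)(C)C)O[Si](CC)(CC)CC.F[B-](F)(F)F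
A3 | alternative 2 | ten-membered trienolide with ring-cis C1=C10, Z C2=C3 and ring-trans C4=C5 | CC[C@@H](C)C(=O)O[C@H]1C/C(CO)=C\C=C/C(C)=C/[C@H]2OC(=O)C(COC(C)=O)=C12
A4 | alternative 2 | cis-fused eudesma-1,3-dien-6,12-olide (C5–C10 bond intact) | CC[C@@H](C)C(=O)O[C@H]1C[C@@]2(CO)C=CC=C(C)[C@H]2[C@H]2OC(=O)C(COC(C)=O)=C12
A5 | alternative 3 | ten-membered trienol with C6 hydroxyl and the C7 2-propenyl unit | COc1ccc(CO[C@H]2C/C(CO[Si](c3ccccc3)(c3ccccc3)C(C)(C)C)=C\C=C/C(C)=C/[C@@H](O)[C@@H]2C(=C)CO[Si](C)(C)C(C)(C)C)cc1
A6 | alternative 3 | 13-membered diallylic ether with oxygen between C6 and C13 | COc1ccc(CO[C@H]2C/C(CO[Si](c3ccccc3)(c3ccccc3)C(C)(C)C)=C\C=C/C(C)=C/COC/C(CO[Si](C)(C)C(C)(C)C)=C/2)cc1
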